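**Strategy.** Numbering: five-membered ring C1(CH3)–C2–C3–C4(OH, isopropyl)–C5; seven-membered ring C1–C5–C6(O-aroyl)–C7–C8(CH3)=C9–C10(O-isovaleryl). The seven-membered ring is opened at C6–C7. The key step exploits the homoallylic alcohol C6(OH)–C7H2–C8(CH3)=C9 of this ring together with the C10 oxygen: a Me2AlCl-promoted type 2 carbonyl-ene reaction of a cyclopentane carrying a cis formyl group (C6) and a 3-methylbut-3-enoyl group (C10 to C7) closes the ring, sets C6 and leaves an alkene that the C10 ketone draws into the C8=C9 position. The precursor comes from a cis-fused bicyclic lactone that fixes C1 and C5 and lets the C4 hydroxyl enter from the convex face.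

Key step: step 10

Remark (assumption): the facial sense of the rhodium/(R)-BINAP alkenylation in step 2 is taken by analogy with 1,4-additions to cyclic enones; if the opposite sense were found, (S)-BINAP would be used and nothing else changes.

Step 1
Reactants: 1 3-methylbut-1-yne
Product: 3 4,4,5,5-tetramethyl-2-(3-methylbut-1-en-2-yl)-1,3,2-dioxaborolane, via alkenylalane 2 (not isolated)
Conditions: iBu2AlH (1.3 equiv), NiCl2(dppp) (3 mol%), THF, 0 °C to rt; then 2-methoxy-4,4,5,5-tetramethyl-1,3,2-dioxaborolane, 0 °C to rt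
Reagents that add atoms: 2-methoxy-4,4,5,5-tetramethyl-1,3,2-dioxaborolane, COB1OC(C)(C)C(C)(C)O1
Why: Nickel-catalysed α-selective (Markovnikov) hydroalumination of the terminal alkyne puts aluminium on the internal carbon, and aluminium-to-boron exchange with the methoxyborolane should give the 1,1-disubstituted alkenyl boronate.

Step 2
Reactants: 3 4,4,5,5-tetramethyl-2-(3-methylbut-1-en-2-yl)-1,3,2-dioxaborolane; 4 furan-2(5H)-one
Product: 5 (4R)-4-(3-methylbut-1-en-2-yl)oxolan-2-one
Conditions: [Rh(cod)(OH)]2 (3 mol%), (R)-BINAP (7 mol%), K3PO4 (0.5 equiv), dioxane/H2O 10:1, 60 °C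
Reagents that add atoms: none
Why: Hayashi–Miyaura rhodium-catalysed asymmetric 1,4-addition, in which the alkenylrhodium species adds to the butenolide face selected by (R)-BINAP and the rhodium enolate is protonated by water, should set C5 of the target (4R in 5).

Step 3
Reactants: 5 (4R)-4-(3-methylbut-1-en-2-yl)oxolan-2-one
Product: 6 (3S,4R)-4-(3-methylbut-1-en-2-yl)-3-(prop-2-en-1-yl)oxolan-2-one (trans)
Conditions: LiN(iPr)2 (1.1 equiv), THF, −78 °C; allyl bromide, −78 to −40 °C
Reagents that add atoms: allyl bromide, C=CCBr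
Why: Lactone enolate alkylation, the electrophile entering anti to the β-alkenyl group to give the trans lactone.

Step 4
Reactants: 6 (3S,4R)-4-(3-methylbut-1-en-2-yl)-3-(prop-2-en-1-yl)oxolan-2-one
Product: 7 (3R,4S)-3-methyl-4-(3-methylbut-1-en-2-yl)-3-(prop-2-en-1-yl)oxolan-2-one
Conditions: LiN(iPr)2 (1.2 equiv), THF, −78 °C; CH3I, DMPU, −78 to −20 °C
Reagents that add atoms: iodomethane, CI
Why: Second enolate alkylation, in which iodomethane again enters anti to the β-alkenyl group, creates quaternary C1 with the methyl trans and the allyl group cis to the alkenyl arm, as the ring closure and the target require.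

Step 5
Reactants: 7 (3R,4S)-3-methyl-4-(3-methylbut-1-en-2-yl)-3-(prop-2-en-1-yl)oxolan-2-one
Product: 8 (3aS,6aR)-6a-methyl-4-(propan-2-yl)-3,3a,6,6a-tetrahydro-1H-cyclopenta[c]furan-1-one
Conditions: second-generation Grubbs catalyst RuCl2(=CHPh)(PCy3)(SIMes) (5 mol%), CH2Cl2 (0.01 M), 40 °C
Reagents that add atoms: none
Why: Ring-closing metathesis of the cis-disposed allyl and 1,1-disubstituted alkenyl groups forms the trisubstituted cyclopentene C3=C4 and with it the cis-fused bicyclic lactone.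

Step 6
Reactants: 8 (3aS,6aR)-6a-methyl-4-(propan-2-yl)-3,3a,6,6a-tetrahydro-1H-cyclopenta[c]furan-1-one
Product: 9 (3aS,4S,6aR)-4-hydroxy-6a-methyl-4-(propan-2-yl)hexahydro-1H-cyclopenta[c]furan-1-one
Conditions: Co(acac)2 (20 mol%), PhSiH3 (2.5 equiv), O2 (1 atm), THF, rt
Reagents that add atoms: dioxygen, O=O
Why: Mukaiyama hydration, in which hydrogen-atom transfer from a cobalt hydride to C3 gives the tertiary C4 radical that should capture oxygen on the convex face (anti to the lactone CH2 on C5), puts the hydroxyl cis to H5 and the isopropyl group on the concave face (4S).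

Step 7
Reactants: 9 (3aS,4S,6aR)-4-hydroxy-6a-methyl-4-(propan-2-yl)hexahydro-1H-cyclopenta[c]furan-1-one
Product: 10 (3aS,4S,6aR)-6a-methyl-4-(propan-2-yl)-4-[(triethylsilyl)oxy]hexahydro-1H-cyclopenta[c]furan-1-one
Conditions: Et3SiOTf, 2,6-lutidine, CH2Cl2, 0 °C to rt
Reagents that add atoms: triethylsilyl trifluoromethanesulfonate, CC[Si](CC)(CC)OS(=O)(=O)C(F)(F)F
Why: Silylation of the hindered tertiary alcohol with a silyl triflate gives a non-chelating ether that later blocks retro-aldol cleavage of the β-oxy aldehyde.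

Step 8
Reactants: 10 (3aS,4S,6aR)-6a-methyl-4-(propan-2-yl)-4-[(triethylsilyl)oxy]hexahydro-1H-cyclopenta[c]furan-1-one
Product: 11 (3aS,4S,6aR)-6a-methyl-1-(2-methylprop-2-en-1-yl)-4-(propan-2-yl)-4-[(triethylsilyl)oxy]hexahydro-1H-cyclopenta[c]furan-1-ol (lactol, anomer mixture, in equilibrium with the open hydroxy ketone)
Conditions: 2-methylallylmagnesium chloride (1.2 equiv), THF, −78 °C; AcOH quench at −78 °C
Reagents that add atoms: 2-methylallylmagnesium chloride, C=C(C)C[Mg]Cl
Why: 1,2-Addition of the allylic Grignard reagent to the lactone should stop at the magnesium hemiketalate, which is stable at −78 °C next to the quaternary carbon, and the cold acidic quench avoids conjugation of the β,γ-unsaturated ketone.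

Step 9
Reactants: 11 (3aS,4S,6aR)-6a-methyl-1-(2-methylprop-2-en-1-yl)-4-(propan-2-yl)-4-[(triethylsilyl)oxy]hexahydro-1H-cyclopenta[c]furan-1-ol
Product: 12 (1R,2R,5S)-2-methyl-2-(3-methylbut-3-enoyl)-5-(propan-2-yl)-5-[(triethylsilyl)oxy]cyclopentane-1-carbaldehyde
Conditions: Dess–Martin periodinane (1.5 equiv), NaHCO3, CH2Cl2, 0 °C to rt; used crude
Reagents that add atoms: none
Why: Dess–Martin oxidation acts on the primary alcohol of the open hydroxy-ketone tautomer (the hemiketal carbon bears no hydrogen), and the buffered base-free medium should preserve C5 and the β,γ-alkene.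

Step 10
Reactants: 12 (1R,2R,5S)-2-methyl-2-(3-methylbut-3-enoyl)-5-(propan-2-yl)-5-[(triethylsilyl)oxy]cyclopentane-1-carbaldehyde
Product: 13 (3S,3aS,4R,8aR)-4-hydroxy-8a-methyl-6-methylidene-3-(propan-2-yl)-3-[(triethylsilyl)oxy]octahydroazulen-8(1H)-one
Conditions: Me2AlCl (2.0 equiv), CH2Cl2, −78 to −30 °C; aqueous Rochelle salt
Reagents that add atoms: none
Why: Me2AlCl activates the hindered aldehyde and the terminal alkene carbon C7 attacks C6 while a hydrogen of the allylic methyl C14 shifts to oxygen through a six-membered array, a type 2 intramolecular carbonyl-ene reaction (tether on the central ene carbon) whose closest precedent is the Me2AlCl-promoted closure of ω-methallyl aldehydes to 3-methylenecycloheptanols. The ring closes in a 7-exo-trig sense at the carbonyl carbon, with C7 and C8 becoming ring atoms and the double bond moving to the exocyclic C8=C14 position; the cis formyl and acyl arms, fixed since lactone 8, hold the two termini within reach. The new stereocentre C6 is controlled by C5 and the β-silyloxy carbon C4: approach of C7 anti to the bulky C4 (Felkin–Anh) with the C6=O and C4–O dipoles opposed (the 1,3-anti preference of β-silyloxy aldehydes under a non-chelating Lewis acid) should put O6 on the concave face, which is 4R in azulene numbering. The step needs ene closure to win over Lewis-acid enolisation and aldol closure of the β,γ-unsaturated ketone onto the aldehyde and over epimerisation at C5; low temperature, the base-free medium and the proton-scavenging Al–CH3 bonds should secure this, and any C8 chloride or endocyclic isomer formed alongside 13 converges to 14 in step 11.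

Step 11
Reactants: 13 (3S,3aS,4R,8aR)-4-hydroxy-8a-methyl-6-methylidene-3-(propan-2-yl)-3-[(triethylsilyl)oxy]octahydroazulen-8(1H)-one
Product: 14 (3S,3aS,4R,8aR)-4-hydroxy-6,8a-dimethyl-3-(propan-2-yl)-3-[(triethylsilyl)oxy]-2,3,3a,4,5,8a-hexahydroazulen-8(1H)-one
Conditions: DBU (0.3 equiv), CH2Cl2, rt
Reagents that add atoms: none
Why: Base-mediated β,γ- to α,β-enone isomerisation through the dienolate (deprotonation at C9, reprotonation at C14) should place the alkene at C8=C9 in conjugation with the C10 ketone, and the free C6 hydroxyl, a poor leaving group, precludes vinylogous β-elimination.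

Step 12
Reactants: 14 (3S,3aS,4R,8aR)-4-hydroxy-6,8a-dimethyl-3-(propan-2-yl)-3-[(triethylsilyl)oxy]-2,3,3a,4,5,8a-hexahydroazulen-8(1H)-one
Product: 15 (3S,3aS,4R,8aR)-6,8a-dimethyl-8-oxo-3-(propan-2-yl)-3-[(triethylsilyl)oxy]-1,2,3,3a,4,5,8,8a-octahydroazulen-4-yl 4-[(tert-butyldimethylsilyl)oxy]benzoate
Conditions: 4-[(tert-butyldimethylsilyl)oxy]benzoic acid (1.5 equiv), 1-chloro-N,N,2-trimethylprop-1-en-1-amine, CH2Cl2, 0 °C to rt; then 14, pyridine, DMAP (0.2 equiv), 0 °C to rt
Reagents that add atoms: 4-[(tert-butyldimethylsilyl)oxy]benzoic acid, O=C(O)c1ccc(O[Si](C)(C)C(C)(C)C)cc1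
Why: DMAP-catalysed acylation of the secondary C6 alcohol by the acid chloride generated in the flask proceeds with retention at C6, the tertiary silyl ether being inert and the weakly basic medium avoiding elimination of the new δ-acyloxy enone.

Step 13
Reactants: 15 (3S,3aS,4R,8aR)-6,8a-dimethyl-8-oxo-3-(propan-2-yl)-3-[(triethylsilyl)oxy]-1,2,3,3a,4,5,8,8a-octahydroazulen-4-yl 4-[(tert-butyldimethylsilyl)oxy]benzoate
Product: 16 (3S,3aS,4R,8S,8aR)-8-hydroxy-6,8a-dimethyl-3-(propan-2-yl)-3-[(triethylsilyl)oxy]-1,2,3,3a,4,5,8,8a-octahydroazulen-4-yl 4-[(tert-butyldimethylsilyl)oxy]benzoate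
Conditions: NaBH4, CeCl3·7H2O, MeOH, −78 °C
Reagents that add atoms: none
Why: Luche 1,2-reduction should deliver hydride to the C10 carbonyl from the convex face, anti to the cyclopentane ring, giving the 8S allylic alcohol with its oxygen on the concave face.

Step 14
Reactants: 16 (3S,3aS,4R,8S,8aR)-8-hydroxy-6,8a-dimethyl-3-(propan-2-yl)-3-[(triethylsilyl)oxy]-1,2,3,3a,4,5,8,8a-octahydroazulen-4-yl 4-[(tert-butyldimethylsilyl)oxy]benzoate
Product: 17 (3S,3aS,4R,8S,8aR)-6,8a-dimethyl-8-[(3-methylbutanoyl)oxy]-3-(propan-2-yl)-3-[(triethylsilyl)oxy]-1,2,3,3a,4,5,8,8a-octahydroazulen-4-yl 4-[(tert-butyldimethylsilyl)oxy]benzoate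
Conditions: 3-methylbutanoyl chloride, pyridine, DMAP (0.2 equiv), CH2Cl2, 0 °C to rt
Reagents that add atoms: 3-methylbutanoyl chloride, CC(C)CC(=O)Cl
Why: DMAP-catalysed acylation of the allylic alcohol with the acid chloride occurs at oxygen with retention at C10.

Step 15
Reactants: 17 (3S,3aS,4R,8S,8aR)-6,8a-dimethyl-8-[(3-methylbutanoyl)oxy]-3-(propan-2-yl)-3-[(triethylsilyl)oxy]-1,2,3,3a,4,5,8,8a-octahydroazulen-4-yl 4-[(tert-butyldimethylsilyl)oxy]benzoate
Product: 18 (3S,3aS,4R,8S,8aR)-3-hydroxy-6,8a-dimethyl-8-[(3-methylbutanoyl)oxy]-3-(propan-2-yl)-1,2,3,3a,4,5,8,8a-octahydroazulen-4-yl 4-hydroxybenzoate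
Conditions: HF·pyridine, pyridine, THF, 0 °C to rt
Reagents that add atoms: none
Why: Fluoride-mediated desilylation with buffered HF·pyridine should cleave the aryl tert-butyldimethylsilyl ether and the tertiary triethylsilyl ether in one operation while leaving both esters and the allylic C–O bond intact.

**Compound list**

1 | 3-methylbut-1-yne | C#CC(C)C | starting material
2 | diisobutyl(3-methylbut-1-en-2-yl)alumane | C=C([Al](CC(C)C)CC(C)C)C(C)C | intermediate
3 | 4,4,5,5-tetramethyl-2-(3-methylbut-1-en-2-yl)-1,3,2-dioxaborolane | C=C(B1OC(C)(C)C(C)(C)O1)C(C)C | intermediate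
4 | furan-2(5H)-one | O=C1OCC=C1 | starting material
5 | (4R)-4-(3-methylbut-1-en-2-yl)oxolan-2-one | O=C1OC[C@@H](C(=C)C(C)C)C1 | intermediate
6 | (3S,4R)-4-(3-methylbut-1-en-2-yl)-3-(prop-2-en-1-yl)oxolan-2-one | O=C1OC[C@@H](C(=C)C(C)C)[C@@H]1CC=C | intermediate
7 | (3R,4S)-3-methyl-4-(3-methylbut-1-en-2-yl)-3-(prop-2-en-1-yl)oxolan-2-one | O=C1OC[C@@H](C(=C)C(C)C)[C@@]1(C)CC=C | intermediate
8 | (3aS,6aR)-6a-methyl-4-(propan-2-yl)-3,3a,6,6a-tetrahydro-1H-cyclopenta[c]furan-1-one | O=C1OC[C@@H]2[C@@]1(C)CC=C2C(C)C | intermediate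
9 | (3aS,4S,6aR)-4-hydroxy-6a-methyl-4-(propan-2-yl)hexahydro-1H-cyclopenta[c]furan-1-one | O=C1OC[C@@H]2[C@@]1(C)CC[C@]2(O)C(C)C | intermediate
10 | (3aS,4S,6aR)-6a-methyl-4-(propan-2-yl)-4-[(triethylsilyl)oxy]hexahydro-1H-cyclopenta[c]furan-1-one | O=C1OC[C@@H]2[C@@]1(C)CC[C@]2(O[Si](CC)(CC)CC)C(C)C | intermediate
11 | (3aS,4S,6aR)-6a-methyl-1-(2-methylprop-2-en-1-yl)-4-(propan-2-yl)-4-[(triethylsilyl)oxy]hexahydro-1H-cyclopenta[c]furan-1-ol (anomer mixture) | C=C(C)CC1(O)OC[C@@H]2[C@@]1(C)CC[C@]2(O[Si](CC)(CC)CC)C(C)C | intermediate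
12 | (1R,2R,5S)-2-methyl-2-(3-methylbut-3-enoyl)-5-(propan-2-yl)-5-[(triethylsilyl)oxy]cyclopentane-1-carbaldehyde | C=C(C)CC(=O)[C@]1(C)CC[C@](O[Si](CC)(CC)CC)(C(C)C)[C@@H]1C=O | intermediate
13 | (3S,3aS,4R,8aR)-4-hydroxy-8a-methyl-6-methylidene-3-(propan-2-yl)-3-[(triethylsilyl)oxy]octahydroazulen-8(1H)-one | C=C1CC(=O)[C@]2(C)CC[C@](O[Si](CC)(CC)CC)(C(C)C)[C@@H]2[C@H](O)C1 | intermediate
14 | (3S,3aS,4R,8aR)-4-hydroxy-6,8a-dimethyl-3-(propan-2-yl)-3-[(triethylsilyl)oxy]-2,3,3a,4,5,8a-hexahydroazulen-8(1H)-one | CC1=CC(=O)[C@]2(C)CC[C@](O[Si](CC)(CC)CC)(C(C)C)[C@@H]2[C@H](O)C1 | intermediate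
15 | (3S,3aS,4R,8aR)-6,8a-dimethyl-8-oxo-3-(propan-2-yl)-3-[(triethylsilyl)oxy]-1,2,3,3a,4,5,8,8a-octahydroazulen-4-yl 4-[(tert-butyldimethylsilyl)oxy]benzoate | CC1=CC(=O)[C@]2(C)CC[C@](O[Si](CC)(CC)CC)(C(C)C)[C@@H]2[C@H](OC(=O)c2ccc(O[Si](C)(C)C(C)(C)C)cc2)C1 | intermediate
16 | (3S,3aS,4R,8S,8aR)-8-hydroxy-6,8a-dimethyl-3-(propan-2-yl)-3-[(triethylsilyl)oxy]-1,2,3,3a,4,5,8,8a-octahydroazulen-4-yl 4-[(tert-butyldimethylsilyl)oxy]benzoate | CC1=C[C@H](O)[C@]2(C)CC[C@](O[Si](CC)(CC)CC)(C(C)C)[C@@H]2[C@H](OC(=O)c2ccc(O[Si](C)(C)C(C)(C)C)cc2)C1 | intermediate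
17 | (3S,3aS,4R,8S,8aR)-6,8a-dimethyl-8-[(3-methylbutanoyl)oxy]-3-(propan-2-yl)-3-[(triethylsilyl)oxy]-1,2,3,3a,4,5,8,8a-octahydroazulen-4-yl 4-[(tert-butyldimethylsilyl)oxy]benzoate | CC1=C[C@H](OC(=O)CC(C)C)[C@]2(C)CC[C@](O[Si](CC)(CC)CC)(C(C)C)[C@@H]2[C@H](OC(=O)c2ccc(O[Si](C)(C)C(C)(C)C)cc2)C1 | intermediate
18 | (3S,3aS,4R,8S,8aR)-3-hydroxy-6,8a-dimethyl-8-[(3-methylbutanoyl)oxy]-3-(propan-2-yl)-1,2,3,3a,4,5,8,8a-octahydroazulen-4-yl 4-hydroxybenzoate | CC1=C[C@H](OC(=O)CC(C)C)[C@]2(C)CC[C@](O)(C(C)C)[C@@H]2[C@H](OC(=O)c2ccc(O)cc2)C1 | target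

**Total step count:** 15. **Longest linear sequence:** 15 steps (from 1).

**Steps most likely to fail**

Step 10 (key ring closure). The alkene is inductively deactivated by the neighbouring ketone, so the ene reaction may be slow; the Lewis acid may instead enolise the β,γ-unsaturated ketone and close a five-membered aldol ring onto the aldehyde; facial selectivity at C6 may be poor. Fallback, setting out from 10 and returning at 13: an intramolecular Hosomi–Sakurai allylation, in which a more nucleophilic allylsilane attacks the aldehyde through an open transition state under a non-chelating Lewis acid. Lactone 10 is treated at −78 °C with [2-(trimethylsilylmethyl)prop-2-en-1-yl]magnesium chloride (from commercial 2-(chloromethyl)allyltrimethylsilane and magnesium) to give the allylsilane lactol F1. Dess–Martin oxidation of its open tautomer gives the allylsilane keto aldehyde F2. BF3·OEt2 in CH2Cl2 at −78 °C should then join C7 to C6 with loss of silicon from C14, delivering the same exocyclic alkene 13.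

Step 8 (mono-addition to the lactone). Collapse of the hemiketalate and a second Grignard addition, or base-induced conjugation of the β,γ-unsaturated ketone in the open tautomer, may erode the product. Fallback, setting out from 10 and returning at 12: reduction with iBu2AlH in CH2Cl2 at −78 °C gives the lactol F3. Its open aldehyde form is trapped by 2-methylallylmagnesium chloride to give the diol F4 (both C10 epimers are usable). Excess Dess–Martin periodinane with NaHCO3 oxidises both carbinols to keto aldehyde 12.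

Step 2 (asymmetric alkenylation). The hindered α-branched alkenyl boronate may transmetalate slowly, protodeboronate, or add to the poorly reactive butenolide with insufficient enantioselectivity. Fallback, setting out from 1 (through alkenylalane 2) and returning at 5: an auxiliary-controlled cuprate addition to an acyclic acceptor. Iodinolysis of 2 gives 2-iodo-3-methylbut-1-ene F5. Halogen–lithium exchange (tBuLi, −78 °C) and CuBr·SMe2 form the alkenylcuprate. This should add to (4S)-4-benzyl-3-[(2E)-4-{[tert-butyl(dimethyl)silyl]oxy}but-2-enoyl]-1,3-oxazolidin-2-one F6, made from (S)-4-benzyloxazolidin-2-one and (E)-4-[(tert-butyldimethylsilyl)oxy]but-2-enoic acid by the pivaloyl mixed-anhydride method. Attack anti to the benzyl group of the chelated s-cis imide gives (4S)-4-benzyl-3-[(3R)-3-({[tert-butyl(dimethyl)silyl]oxy}methyl)-5-methyl-4-methylidenehexanoyl]-1,3-oxazolidin-2-one F7. Desilylation with HF·pyridine frees the primary alcohol, which lactonises with release of the auxiliary to give 5.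

**Further compounds**

F1 | step 10 | (3aS,4S,6aR)-6a-methyl-4-(propan-2-yl)-4-[(triethylsilyl)oxy]-1-{2-[(trimethylsilyl)methyl]prop-2-en-1-yl}hexahydro-1H-cyclopenta[c]furan-1-ol | C=C(C[Si](C)(C)C)CC1(O)OC[C@@H]2[C@@]1(C)CC[C@]2(O[Si](CC)(CC)CC)C(C)C
F2 | step 10 | (1R,2R,5S)-2-methyl-5-(propan-2-yl)-5-[(triethylsilyl)oxy]-2-{3-[(trimethylsilyl)methyl]but-3-enoyl}cyclopentane-1-carbaldehyde | C=C(C[Si](C)(C)C)CC(=O)[C@]1(C)CC[C@](O[Si](CC)(CC)CC)(C(C)C)[C@@H]1C=O
F3 | step 8 | (3aS,4S,6aR)-6a-methyl-4-(propan-2-yl)-4-[(triethylsilyl)oxy]hexahydro-1H-cyclopenta[c]furan-1-ol | OC1OC[C@@H]2[C@@]1(C)CC[C@]2(O[Si](CC)(CC)CC)C(C)C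
F4 | step 8 | 1-[(1R,2S,3S)-2-(hydroxymethyl)-1-methyl-3-(propan-2-yl)-3-[(triethylsilyl)oxy]cyclopentyl]-3-methylbut-3-en-1-ol | C=C(C)CC(O)[C@]1(C)CC[C@](O[Si](CC)(CC)CC)(C(C)C)[C@@H]1CO
F5 | step 2 | 2-iodo-3-methylbut-1-ene | C=C(I)C(C)C
F6 | step 2 | (4S)-4-benzyl-3-[(2E)-4-{[tert-butyl(dimethyl)silyl]oxy}but-2-enoyl]-1,3-oxazolidin-2-one | O=C(/C=C/CO[Si](C)(C)C(C)(C)C)N1[C@@H](Cc2ccccc2)COC1=O
F7 | step 2 | (4S)-4-benzyl-3-[(3R)-3-({[tert-butyl(dimethyl)silyl]oxy}methyl)-5-methyl-4-methylidenehexanoyl]-1,3-oxazolidin-2-one | O=C(C[C@@H](CO[Si](C)(C)C(C)(C)C)C(=C)C(C)C)N1[C@@H](Cc2ccccc2)COC1=O
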